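Ring A is a phloroglucinol. Its aryloxy carbon C1 lies between the hydroxyl carbons C2 and C6, and the third hydroxyl sits at C4. This is the oxygen pattern of a folded triketide chain whose terminal carbon carries the ring B oxygen.
Key disconnection: the C1–C2 bond of ring A (C6–C1 of the chain). It leads back to a methyl 6-aryloxy-3,5-dioxohexanoate, which closes by intramolecular Claisen condensation and aromatisation.
The chain comes from the methyl acetoacetate dianion and an aryloxyacetic Weinreb amide, so the crowded ring A–O–ring B bond is made by O-alkylation of the ring B–C–D–E phenol at an sp3 carbon.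
The tetramer phenol grows from ring E towards ring B by three turns of one cycle: CuI-catalysed Ullmann coupling of the phenol with a bromobenzaldehyde, then Baeyer–Villiger oxidation of the formyl group to the next phenol.
Rings E, D, C and B are bought as arenes and joined in that order. Ring A is the only ring formed, and it is formed last, before global O-demethylation.

Key step: step 11

Remark: the β,δ-diketo ester and the cyclohexanetrione are drawn as keto tautomers although they should exist largely as enols. The target has no stereocentre, so no stereocontrol is needed.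
Shorthand: BCDE-aryl = 2-{3,4-dimethoxy-5-[3,4,5-trimethoxy-2-(3,4,5-trimethoxyphenoxy)phenoxy]phenoxy}-3,5-dimethoxyphenyl, bonded through ring B C1.

Step 1
Reactants: 1 3,4,5-trimethoxybenzaldehyde
Product: 2 2-bromo-3,4,5-trimethoxybenzaldehyde
Conditions: NBS (1.1 equiv), CHCl3, reflux
Reagents that add atoms: N-bromosuccinimide, O=C1CCC(=O)N1Br
Why: Electrophilic aromatic bromination; the two free ring positions are equivalent and each is ortho and para to methoxy groups, so a single monobromide is expected.

Step 2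
Reactants: 2 2-bromo-3,4,5-trimethoxybenzaldehyde; 3 3,4,5-trimethoxyphenol
Product: 4 3,4,5-trimethoxy-2-(3,4,5-trimethoxyphenoxy)benzaldehyde
Conditions: CuI (10 mol %), N,N-dimethylglycine (30 mol %), Cs2CO3 (2 equiv), 1,4-dioxane, 100 °C, argon
Reagents that add atoms: none
Why: Ligand-accelerated Ullmann diaryl ether synthesis; phenol 3 has hydrogen at both ortho positions, and the ortho-formyl group of 2 assists copper insertion into the doubly flanked C–Br bond, as in the classical couplings of 2-bromo-3,4,5-trialkoxybenzoyl compounds.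

Step 3
Reactants: 4 3,4,5-trimethoxy-2-(3,4,5-trimethoxyphenoxy)benzaldehyde
Product: 6 3,4,5-trimethoxy-2-(3,4,5-trimethoxyphenoxy)phenol, via aryl formate 5 (not isolated)
Conditions: mCPBA (1.3 equiv), CH2Cl2, 0 °C to rt; aq Na2S2O3/NaHCO3 wash; then K2CO3 (0.2 equiv), MeOH, rt, argon
Reagents that add atoms: meta-chloroperoxybenzoic acid (mCPBA), OOC(=O)c1cccc(Cl)c1
Why: Baeyer–Villiger oxidation of an electron-rich benzaldehyde, in which the ortho-aryloxy and para-methoxy donors make aryl migration faster than hydride migration, followed by carbonate-catalysed methanolysis of the formate.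

Step 4
Reactants: 6 3,4,5-trimethoxy-2-(3,4,5-trimethoxyphenoxy)phenol; 7 3-bromo-4,5-dimethoxybenzaldehyde
Product: 8 3,4-dimethoxy-5-[3,4,5-trimethoxy-2-(3,4,5-trimethoxyphenoxy)phenoxy]benzaldehyde
Conditions: CuI (10 mol %), picolinic acid (20 mol %), K3PO4 (2 equiv), DMSO, 90 °C, argon
Reagents that add atoms: none
Why: Ullmann-type C–O coupling under the CuI/picolinic acid system used for hindered partners; the bromide carries only one ortho substituent and an electron-withdrawing, non-enolisable formyl group that also marks the next phenol oxygen.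

Step 5
Reactants: 8 3,4-dimethoxy-5-[3,4,5-trimethoxy-2-(3,4,5-trimethoxyphenoxy)phenoxy]benzaldehyde
Product: 10 3,4-dimethoxy-5-[3,4,5-trimethoxy-2-(3,4,5-trimethoxyphenoxy)phenoxy]phenol, via aryl formate 9 (not isolated)
Conditions: mCPBA (1.3 equiv), CH2Cl2, 0 °C to rt; aq Na2S2O3/NaHCO3 wash; then K2CO3 (0.2 equiv), MeOH, rt, argon
Reagents that add atoms: meta-chloroperoxybenzoic acid (mCPBA), OOC(=O)c1cccc(Cl)c1
Why: Baeyer–Villiger oxidation and formate methanolysis; the para-methoxy group drives aryl migration, as in the known conversion of 3,4,5-trialkoxybenzaldehydes into the phenols.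

Step 6
Reactants: 11 3,5-dimethoxybenzaldehyde
Product: 12 2-bromo-3,5-dimethoxybenzaldehyde
Conditions: NBS (1.0 equiv), MeCN, 0 °C to rt
Reagents that add atoms: N-bromosuccinimide, O=C1CCC(=O)N1Br
Why: Electrophilic aromatic bromination; C2 (equivalent to C6) is ortho to one methoxy group and para to the other, and it is less crowded than C4 between the two methoxy groups, which is the established regiochemistry for this aldehyde.

Step 7
Reactants: 10 3,4-dimethoxy-5-[3,4,5-trimethoxy-2-(3,4,5-trimethoxyphenoxy)phenoxy]phenol; 12 2-bromo-3,5-dimethoxybenzaldehyde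
Product: 13 2-{3,4-dimethoxy-5-[3,4,5-trimethoxy-2-(3,4,5-trimethoxyphenoxy)phenoxy]phenoxy}-3,5-dimethoxybenzaldehyde
Conditions: CuI (10 mol %), N,N-dimethylglycine (30 mol %), Cs2CO3 (2 equiv), 1,4-dioxane, 100 °C, argon
Reagents that add atoms: none
Why: Ligand-accelerated Ullmann diaryl ether synthesis; the hydroxyl of 10 is flanked by two hydrogens, and the ortho-formyl group of 12 activates the crowded C–Br bond just as in step 2.

Step 8
Reactants: 13 2-{3,4-dimethoxy-5-[3,4,5-trimethoxy-2-(3,4,5-trimethoxyphenoxy)phenoxy]phenoxy}-3,5-dimethoxybenzaldehyde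
Product: 15 2-{3,4-dimethoxy-5-[3,4,5-trimethoxy-2-(3,4,5-trimethoxyphenoxy)phenoxy]phenoxy}-3,5-dimethoxyphenol (BCDE-aryl–OH), via aryl formate 14 (not isolated)
Conditions: mCPBA (1.5 equiv), NaHCO3, CH2Cl2, 0 °C to rt; aq Na2S2O3 wash; then K2CO3 (0.2 equiv), MeOH, rt, argon
Reagents that add atoms: meta-chloroperoxybenzoic acid (mCPBA), OOC(=O)c1cccc(Cl)c1
Why: Baeyer–Villiger oxidation of a 2-aryloxybenzaldehyde, a substrate type known to give the aryl formate because the ortho oxygen lone pair supports aryl migration; methanolysis then frees the ring B phenol that will carry ring A.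

Step 9
Reactants: 15 BCDE-aryl–OH; 16 2-chloro-N-methoxy-N-methylacetamide
Product: 17 2-(BCDE-aryloxy)-N-methoxy-N-methylacetamide
Conditions: K2CO3 (2 equiv), DMF, 60 °C
Reagents that add atoms: none
Why: Williamson ether synthesis (SN2 at a primary α-chloro amide carbon); the future ring A–O–ring B bond is thus made at an unhindered sp3 carbon, and the Weinreb amide is stable to carbonate.

Step 10
Reactants: 17 2-(BCDE-aryloxy)-N-methoxy-N-methylacetamide; 18 methyl acetoacetate
Product: 20 methyl 6-(BCDE-aryloxy)-3,5-dioxohexanoate, via methyl acetoacetate dianion 19 (not isolated)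
Conditions: 18 (2.5 equiv), NaH (2.5 equiv), THF, 0 °C; n-BuLi (2.5 equiv), 0 °C; then 17, −78 °C to 0 °C; then 1 M HCl
Reagents that add atoms: none
Why: γ-Acylation of a β-keto ester dianion by a Weinreb amide, a known entry to β,δ-diketo esters; the terminal carbanion is the more nucleophilic site, and the chelated tetrahedral adduct lasts until the acidic quench, which prevents over-addition.

Step 11
Reactants: 20 methyl 6-(BCDE-aryloxy)-3,5-dioxohexanoate
Product: 22 2-(BCDE-aryloxy)benzene-1,3,5-triol (ring A free triol; ten methyl ethers on rings B to E), via cyclohexane-1,3,5-trione tautomer 21 (not isolated)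
Conditions: NaOMe (5 equiv), degassed MeOH (0.02 M), reflux, argon; then 1 M HCl, 0 °C
Reagents that add atoms: none
Why: In methanolic NaOMe 20 rests as its C4 and C2 enolates, which can only reach four-membered rings, while the minor C5–C6 enolate, favoured by the inductive effect of the aryloxy oxygen on C6, adds to the ester carbonyl C1, expels methoxide and gives trione 21, which enolises at once to the phloroglucinolate of 22. The closest known reaction type is the base-mediated intramolecular Claisen (Dieckmann-type) cyclisation of 3,5-dioxoalkanoates and 3,5,7-trioxoalkanoates to phloroglucinols, the laboratory counterpart of the polyketide route. Ring A closes in the 6-(enolendo)-exo-trig mode through the single new C6–C1 bond, and no stereocentre is formed. The selectivity needed is C-acylation at C6 over O-acylation by the C5 enol oxygen (lactonisation to a 4-hydroxy-2-pyrone): excess methoxide in methanol, matched to the methyl ester, should keep the lactone pathway reversible, whereas aromatisation and deprotonation of the triol make the carbocyclic pathway irreversible. Sodium is chosen over a chelating divalent metal because a chelated 3,5-diketonate fixes O3 and O5 syn and so holds C2 and C6 anti in a W-shaped chain, the opposite of the U-shaped fold that closure requires. The ten aryl methyl ethers and the three diaryl ethers are inert to methoxide, dilution limits intermolecular aldol condensation, and air is excluded because the electron-rich phenolate is oxidisable.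

Step 12
Reactants: 22 2-(BCDE-aryloxy)benzene-1,3,5-triol
Product: 23 pseudopentafuhalol D
Conditions: BBr3 (25 equiv), CH2Cl2, −78 °C to rt, argon; ice-water quench, EtOAc extraction; degassed reversed-phase or Sephadex LH-20 chromatography
Reagents that add atoms: none
Why: BBr3 aryl methyl ether cleavage, in which each methoxy oxygen binds boron and loses MeBr by SN2 at methyl while the diaryl ether bonds offer no sp3 carbon and stay intact; a cold aqueous quench rather than a methanolic one avoids acid-catalysed re-etherification of the phloroglucinol rings.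

Compound list
1 | 3,4,5-trimethoxybenzaldehyde | COc1cc(C=O)cc(OC)c1OC | starting material
2 | 2-bromo-3,4,5-trimethoxybenzaldehyde | COc1cc(C=O)c(Br)c(OC)c1OC | intermediate
3 | 3,4,5-trimethoxyphenol | COc1cc(O)cc(OC)c1OC | starting material
4 | 3,4,5-trimethoxy-2-(3,4,5-trimethoxyphenoxy)benzaldehyde (D–E aldehyde) | COc1cc(C=O)c(Oc2cc(OC)c(OC)c(OC)c2)c(OC)c1OC | intermediate
5 | 3,4,5-trimethoxy-2-(3,4,5-trimethoxyphenoxy)phenyl formate | COc1cc(OC=O)c(Oc2cc(OC)c(OC)c(OC)c2)c(OC)c1OC | intermediate
6 | 3,4,5-trimethoxy-2-(3,4,5-trimethoxyphenoxy)phenol (D–E phenol) | COc1cc(O)c(Oc2cc(OC)c(OC)c(OC)c2)c(OC)c1OC | intermediate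
7 | 3-bromo-4,5-dimethoxybenzaldehyde | COc1cc(C=O)cc(Br)c1OC | starting material
8 | 3,4-dimethoxy-5-[3,4,5-trimethoxy-2-(3,4,5-trimethoxyphenoxy)phenoxy]benzaldehyde (C–D–E aldehyde) | COc1cc(C=O)cc(Oc2cc(OC)c(OC)c(OC)c2Oc2cc(OC)c(OC)c(OC)c2)c1OC | intermediate
9 | 3,4-dimethoxy-5-[3,4,5-trimethoxy-2-(3,4,5-trimethoxyphenoxy)phenoxy]phenyl formate | COc1cc(OC=O)cc(Oc2cc(OC)c(OC)c(OC)c2Oc2cc(OC)c(OC)c(OC)c2)c1OC | intermediate
10 | 3,4-dimethoxy-5-[3,4,5-trimethoxy-2-(3,4,5-trimethoxyphenoxy)phenoxy]phenol (C–D–E phenol) | COc1cc(O)cc(Oc2cc(OC)c(OC)c(OC)c2Oc2cc(OC)c(OC)c(OC)c2)c1OC | intermediate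
11 | 3,5-dimethoxybenzaldehyde | COc1cc(C=O)cc(OC)c1 | starting material
12 | 2-bromo-3,5-dimethoxybenzaldehyde | COc1cc(C=O)c(Br)c(OC)c1 | intermediate
13 | 2-{3,4-dimethoxy-5-[3,4,5-trimethoxy-2-(3,4,5-trimethoxyphenoxy)phenoxy]phenoxy}-3,5-dimethoxybenzaldehyde (B–C–D–E aldehyde) | O=Cc1cc(OC)cc(OC)c1Oc1cc(OC)c(OC)c(Oc2cc(OC)c(OC)c(OC)c2Oc2cc(OC)c(OC)c(OC)c2)c1 | intermediate
14 | BCDE-aryl formate | O=COc1cc(OC)cc(OC)c1Oc1cc(OC)c(OC)c(Oc2cc(OC)c(OC)c(OC)c2Oc2cc(OC)c(OC)c(OC)c2)c1 | intermediate
15 | 2-{3,4-dimethoxy-5-[3,4,5-trimethoxy-2-(3,4,5-trimethoxyphenoxy)phenoxy]phenoxy}-3,5-dimethoxyphenol (B–C–D–E phenol) | Oc1cc(OC)cc(OC)c1Oc1cc(OC)c(OC)c(Oc2cc(OC)c(OC)c(OC)c2Oc2cc(OC)c(OC)c(OC)c2)c1 | intermediate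
16 | 2-chloro-N-methoxy-N-methylacetamide | CON(C)C(=O)CCl | starting material
17 | 2-(BCDE-aryloxy)-N-methoxy-N-methylacetamide | CON(C)C(=O)COc1cc(OC)cc(OC)c1Oc1cc(OC)c(OC)c(Oc2cc(OC)c(OC)c(OC)c2Oc2cc(OC)c(OC)c(OC)c2)c1 | intermediate
18 | methyl acetoacetate | COC(=O)CC(C)=O | starting material
19 | methyl acetoacetate dianion (sodium lithium salt) | COC([O-])=CC([O-])=C.[Na+].[Li+] | intermediate
20 | methyl 6-(BCDE-aryloxy)-3,5-dioxohexanoate | COC(=O)CC(=O)CC(=O)COc1cc(OC)cc(OC)c1Oc1cc(OC)c(OC)c(Oc2cc(OC)c(OC)c(OC)c2Oc2cc(OC)c(OC)c(OC)c2)c1 | intermediate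
21 | 2-(BCDE-aryloxy)cyclohexane-1,3,5-trione | O=C1CC(=O)C(Oc2cc(OC)cc(OC)c2Oc2cc(OC)c(OC)c(Oc3cc(OC)c(OC)c(OC)c3Oc3cc(OC)c(OC)c(OC)c3)c2)C(=O)C1 | intermediate
22 | 2-(BCDE-aryloxy)benzene-1,3,5-triol (pentamer, ring A free triol, ten methyl ethers) | Oc1cc(O)c(Oc2cc(OC)cc(OC)c2Oc2cc(OC)c(OC)c(Oc3cc(OC)c(OC)c(OC)c3Oc3cc(OC)c(OC)c(OC)c3)c2)c(O)c1 | intermediate
23 | pseudopentafuhalol D | Oc1cc(O)c(Oc2cc(O)cc(O)c2Oc2cc(O)c(O)c(Oc3cc(O)c(O)c(O)c3Oc3cc(O)c(O)c(O)c3)c2)c(O)c1 | target

Total step count: 12. Longest linear sequence: 11 steps (steps 1 to 5 and 7 to 12, from 1 to 23); step 6 is a one-step branch.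

Steps most likely to fail

Step 11 (closure of ring A). The closure may stall because the substrate rests as its unproductive C2 and C4 enolates. It may also be diverted by O-acylation of the C5 enol oxygen (lactonisation) or by intermolecular aldol condensation. In the fallback, ring A is bought instead of built, and the ring A–O–ring B bond is made at an aromatic carbon by a fourth turn of the coupling and oxidation cycle. The fallback sets out from 15. CuI/N,N-dimethylglycine/Cs2CO3 coupling in dioxane at 100 °C with a second portion of 12 should give the pentamer aldehyde F1. mCPBA in CH2Cl2 should then give the pentamer aryl formate F2. Catalytic K2CO3 in MeOH should give the pentamer phenol F3, in which ring A is a 2-hydroxy-4,6-dimethoxyphenoxy group. BBr3 in CH2Cl2 then cleaves twelve methyl ethers, and the route is rejoined at 23.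

Step 12 (global demethylation). Ether cleavage may stop short once partly cleaved boron aryloxides precipitate. The pyrogallol-type rings D and E may also oxidise in air during aqueous isolation and chromatography of the free polyphenol. The fallback isolates a protected derivative and releases the phenols afterwards. It sets out from 22. The crude BBr3 product is not purified but is treated at once with Ac2O and pyridine to give the tridecaacetate F4. This compound is stable in air and can be separated on silica gel from incompletely demethylated material. Hydrazinolysis of F4 (N2H4·H2O, degassed MeCN, 0 °C to rt, argon, then dilute acid) removes the thirteen acetates under non-oxidising conditions and rejoins the route at 23.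

Step 4 (ring C–O–ring D coupling). Both partners carry an ortho substituent and the bromide has no ortho or para activating group. Copper insertion may therefore be slow, and hydrodebromination of the bromide may compete. The fallback reverses the way the aryl–copper species is made. It sets out from 7. Miyaura borylation (B2pin2, Pd(dppf)Cl2, KOAc, dioxane, 90 °C) should give the pinacol boronate F5. NaIO4 with aq HCl in THF should give the boronic acid F6. Chan–Evans–Lam coupling of F6 with phenol 6 (Cu(OAc)2, pyridine, 4 Å molecular sieves, CH2Cl2, air, rt) forms the same C–O bond at room temperature by transmetallation to divalent copper, without insertion into a C–Br bond. It rejoins the route at 8.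

Further compounds
F1 | step 11 | 2-(BCDE-aryloxy)-3,5-dimethoxybenzaldehyde (pentamer aldehyde) | O=Cc1cc(OC)cc(OC)c1Oc1cc(OC)cc(OC)c1Oc1cc(OC)c(OC)c(Oc2cc(OC)c(OC)c(OC)c2Oc2cc(OC)c(OC)c(OC)c2)c1
F2 | step 11 | 2-(BCDE-aryloxy)-3,5-dimethoxyphenyl formate (pentamer aryl formate) | O=COc1cc(OC)cc(OC)c1Oc1cc(OC)cc(OC)c1Oc1cc(OC)c(OC)c(Oc2cc(OC)c(OC)c(OC)c2Oc2cc(OC)c(OC)c(OC)c2)c1
F3 | step 11 | 2-(BCDE-aryloxy)-3,5-dimethoxyphenol (pentamer phenol, twelve methyl ethers) | Oc1cc(OC)cc(OC)c1Oc1cc(OC)cc(OC)c1Oc1cc(OC)c(OC)c(Oc2cc(OC)c(OC)c(OC)c2Oc2cc(OC)c(OC)c(OC)c2)c1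
F4 | step 12 | pseudopentafuhalol D tridecaacetate | CC(=O)Oc1cc(OC(C)=O)c(Oc2cc(OC(C)=O)cc(OC(C)=O)c2Oc2cc(OC(C)=O)c(OC(C)=O)c(Oc3cc(OC(C)=O)c(OC(C)=O)c(OC(C)=O)c3Oc3cc(OC(C)=O)c(OC(C)=O)c(OC(C)=O)c3)c2)c(OC(C)=O)c1
F5 | step 4 | 3,4-dimethoxy-5-(4,4,5,5-tetramethyl-1,3,2-dioxaborolan-2-yl)benzaldehyde | COc1cc(C=O)cc(B2OC(C)(C)C(C)(C)O2)c1OC
F6 | step 4 | (5-formyl-2,3-dimethoxyphenyl)boronic acid | COc1cc(C=O)cc(B(O)O)c1OC
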